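Positions are numbered as in chroman-2-one (O1, C2, C3, C4, C4a, C5 to C8, C8a; ring A is the benzo ring). The three phenols are freed last from methyl ethers, and the chalcone arm comes from a Claisen–Schmidt condensation of an 8-acetyl group with 4-methoxybenzaldehyde.
The C4 stereocenter and the C4–phenyl bond come from a rhodium-catalyzed asymmetric 1,4-addition of phenylboronic acid to 8-acetyl-5,7-dimethoxycoumarin; the lactone is therefore carried one oxidation level higher (C3=C4) up to that point.
The coumarin lactone ring, the only ring the route forms, is closed by a [3+3] annulation of the O–C–C unit of (diethoxyphosphoryl)acetic acid onto 3-acetyl-2-fluoro-4,6-dimethoxybenzaldehyde: carboxylate SNAr makes O1–C8a and intramolecular Horner–Wadsworth–Emmons olefination makes C3–C4 (as C3=C4).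
Enabling feature: in ring A, C8a lies between C8, which carries the ketone, and C4a, which carries C4. With C4 as a formyl group, a C8a–F bond has a carbonyl group on each ortho carbon, so C4 and C8a form a 1,3-dielectrophile; since C8a is the only fluorinated carbon, the lactone oxygen cannot end up on C5, the other oxygen-bearing carbon ortho to C4a.
Ring A is bought as 1-fluoro-3,5-dimethoxybenzene and takes up the acetyl and formyl groups by two electrophilic substitutions next to fluorine; the phenyl and 4-hydroxyphenyl rings are bought.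

Key step: step 3

Assumption: compounds 1, 5, 8 and 10 and all reagents are taken as commercial.

Step 1
Reactants: 1 1-fluoro-3,5-dimethoxybenzene
Product: 2 1-(2-fluoro-4,6-dimethoxyphenyl)ethan-1-one
Conditions: AcCl (1.1 equiv), AlCl3 (1.2 equiv), CH2Cl2, −10 °C to 0 °C; cold 1 M HCl work-up
Reagents that add atoms: acetyl chloride, CC(=O)Cl
Why: Friedel–Crafts acylation; the acylium ion should attack C2 of 1, which is para to one methoxy group and ortho to the other and to the small fluorine, in preference to the more crowded C4 between the two methoxy groups, and the acetyl group then deactivates the ring against a second acylation.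

Step 2
Reactants: 2 1-(2-fluoro-4,6-dimethoxyphenyl)ethan-1-one
Product: 4 3-acetyl-2-fluoro-4,6-dimethoxybenzaldehyde, via α-chloro ether 3 (not isolated)
Conditions: Cl2CHOCH3 (1.5 equiv), TiCl4 (2.5 equiv), CH2Cl2, −20 °C to 0 °C; then ice-water
Reagents that add atoms: dichloromethyl methyl ether, COC(Cl)Cl; water, O
Why: Rieche formylation; the TiCl4-activated chloro ether should substitute C3 of 2, the only free position para to a methoxy group (and ortho to the other methoxy group and to fluorine), to give chloro ether 3, which the aqueous work-up hydrolyzes to the aldehyde, whereas C5 between the two methoxy groups is more hindered and has only fluorine para to it.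

Step 3
Reactants: 4 3-acetyl-2-fluoro-4,6-dimethoxybenzaldehyde; 5 (diethoxyphosphoryl)acetic acid (1.2 equiv)
Product: 7 8-acetyl-5,7-dimethoxy-2H-chromen-2-one, via aryl phosphonoacetate 6 (not isolated)
Conditions: Cs2CO3 (2.5 equiv), DMSO, 4 Å molecular sieves, 25 °C then 70 °C
Reagents that add atoms: none
Why: Proposed new method: a domino carboxylate SNAr / intramolecular Horner–Wadsworth–Emmons [3+3] annulation; the closest known reaction types are the O-arylation of carboxylates by aryl fluorides that carry ortho or para acceptor groups and the base-induced ring closure of O-(phosphonoacetyl)salicylaldehydes to coumarins. The cesium carboxylate of 5 should add to the C–F carbon of 4, where the Meisenheimer adduct is stabilized by the two ortho carbonyl groups (formyl and acetyl) and is not opposed by the two methoxy groups, which are meta to this carbon, and loss of fluoride gives aryl ester 6 with the new O–C(aryl) bond. Carbonate then deprotonates the CH2 group of 6, now flanked by an aryl ester and the phosphoryl group, and the carbanion adds to the neighbouring formyl group in a 6-(enolendo)-exo-trig closure, after which syn-elimination of diethyl phosphate from the oxaphosphetane forms C3=C4, cis by ring constraint. No stereocenter is formed. The step needs O-arylation to precede olefination, which the acidity gap in 5 secures (carbonate removes the CO2H proton but not a CH2 proton of the carboxylate, so no intermolecular olefination to an (E)-acrylate that could not lactonize), and it needs the carbanion of 6 to choose the formyl over the acetyl group, which the higher electrophilicity of the aldehyde secures. Because 4 has a single fluorine, the lactone oxygen can only be placed on the carbon between the acetyl and formyl groups.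

Step 4
Reactants: 7 8-acetyl-5,7-dimethoxy-2H-chromen-2-one; 8 phenylboronic acid (5 equiv)
Product: 9 (4R)-8-acetyl-5,7-dimethoxy-4-phenyl-3,4-dihydro-2H-chromen-2-one
Conditions: Rh(acac)(C2H4)2 (3 mol %), (R)-SEGPHOS (3.3 mol %), 1,4-dioxane/H2O 10:1, 60 °C
Reagents that add atoms: none
Why: Hayashi–Miyaura reaction (rhodium-catalyzed asymmetric 1,4-addition of an arylboronic acid to a coumarin): the phenylrhodium–(R)-SEGPHOS complex should insert C3=C4 from the enantioface that this ligand leaves open in coumarins, which corresponds to the (4R) center, and water protonates the rhodium enolate at C3, while the aryl ketone does not react with arylrhodium species under these conditions.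

Step 5
Reactants: 9 (4R)-8-acetyl-5,7-dimethoxy-4-phenyl-3,4-dihydro-2H-chromen-2-one; 10 4-methoxybenzaldehyde (1.2 equiv)
Product: 12 (4R)-5,7-dimethoxy-8-[(2E)-3-(4-methoxyphenyl)prop-2-enoyl]-4-phenyl-3,4-dihydro-2H-chromen-2-one, via aldol adduct 11 (not isolated)
Conditions: BF3·OEt2 (0.5 equiv), 1,4-dioxane, 25 °C
Reagents that add atoms: none
Why: Acid-promoted Claisen–Schmidt (aldol) condensation: BF3 should enolize the aryl methyl ketone far more readily than the lactone, the enol adds to 10 to give aldol 11, and acid-driven dehydration gives the conjugated (E)-enone as the more stable alkene; in the absence of hydroxide or alkoxide the aryl lactone stays closed and the non-enolizable C4 center is not touched.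

Step 6
Reactants: 12 (4R)-5,7-dimethoxy-8-[(2E)-3-(4-methoxyphenyl)prop-2-enoyl]-4-phenyl-3,4-dihydro-2H-chromen-2-one
Product: 14 (4R)-5,7-dihydroxy-8-[(2E)-3-(4-hydroxyphenyl)prop-2-enoyl]-4-phenyl-3,4-dihydro-2H-chromen-2-one, via tris(dibromoboryl) ether 13 (not isolated)
Conditions: BBr3 (8 equiv), CH2Cl2, −78 °C to 20 °C; then H2O, 0 °C
Reagents that add atoms: none
Why: Lewis acid cleavage of aryl methyl ethers: BBr3 borylates each ether oxygen and bromide attacks the methyl carbon (SN2), so only O–CH3 bonds are broken to give borate 13, which water hydrolyzes to the three phenols; the O–aryl bond of the lactone, the enone and the C4 center take no part, and no basic stage arises in which the lactone acyl group could move to the C5 oxygen.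

Compound list
1 | 1-fluoro-3,5-dimethoxybenzene | COc1cc(F)cc(OC)c1 | starting material
2 | 1-(2-fluoro-4,6-dimethoxyphenyl)ethan-1-one | CC(=O)c1c(F)cc(OC)cc1OC | intermediate
3 | 1-[3-(chloro(methoxy)methyl)-2-fluoro-4,6-dimethoxyphenyl]ethan-1-one (racemic) | CC(=O)c1c(F)c(C(Cl)OC)c(OC)cc1OC | intermediate (not isolated)
4 | 3-acetyl-2-fluoro-4,6-dimethoxybenzaldehyde | CC(=O)c1c(F)c(C=O)c(OC)cc1OC | intermediate
5 | (diethoxyphosphoryl)acetic acid | CCOP(=O)(OCC)CC(=O)O | starting material
6 | 2-acetyl-6-formyl-3,5-dimethoxyphenyl (diethoxyphosphoryl)acetate | CCOP(=O)(OCC)CC(=O)Oc1c(C(C)=O)c(OC)cc(OC)c1C=O | intermediate (not isolated)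
7 | 8-acetyl-5,7-dimethoxy-2H-chromen-2-one | O=C1C=Cc2c(OC)cc(OC)c(C(C)=O)c2O1 | intermediate
8 | phenylboronic acid | OB(O)c1ccccc1 | starting material
9 | (4R)-8-acetyl-5,7-dimethoxy-4-phenyl-3,4-dihydro-2H-chromen-2-one | O=C1C[C@H](c2ccccc2)c2c(OC)cc(OC)c(C(C)=O)c2O1 | intermediate
10 | 4-methoxybenzaldehyde | COc1ccc(C=O)cc1 | starting material
11 | (4R)-8-[3-hydroxy-3-(4-methoxyphenyl)propanoyl]-5,7-dimethoxy-4-phenyl-3,4-dihydro-2H-chromen-2-one (both epimers at the carbinol carbon) | O=C1C[C@H](c2ccccc2)c2c(OC)cc(OC)c(C(=O)CC(O)c3ccc(OC)cc3)c2O1 | intermediate (not isolated)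
12 | (4R)-5,7-dimethoxy-8-[(2E)-3-(4-methoxyphenyl)prop-2-enoyl]-4-phenyl-3,4-dihydro-2H-chromen-2-one | O=C1C[C@H](c2ccccc2)c2c(OC)cc(OC)c(C(=O)/C=C/c3ccc(OC)cc3)c2O1 | intermediate
13 | (4R)-5,7-bis[(dibromoboranyl)oxy]-8-[(2E)-3-{4-[(dibromoboranyl)oxy]phenyl}prop-2-enoyl]-4-phenyl-3,4-dihydro-2H-chromen-2-one | O=C1C[C@H](c2ccccc2)c2c(OB(Br)Br)cc(OB(Br)Br)c(C(=O)/C=C/c3ccc(OB(Br)Br)cc3)c2O1 | intermediate (not isolated)
14 | (4R)-5,7-dihydroxy-8-[(2E)-3-(4-hydroxyphenyl)prop-2-enoyl]-4-phenyl-3,4-dihydro-2H-chromen-2-one (CNP0196364.2) | O=C1C[C@H](c2ccccc2)c2c(O)cc(O)c(C(=O)/C=C/c3ccc(O)cc3)c2O1 | target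

Total step count: 6. Longest linear sequence: 6 steps (1 to 14).

Steps most likely to fail

Step 3 (key step). The displacement of fluoride by the weakly nucleophilic carboxylate may be too slow at the crowded C–F carbon. Base-induced reactions of the acetyl group could then take over: aldol condensation with the formyl group of a second molecule, or transfer of the acyl group of 6 from oxygen to the acetyl carbon. Hydrolysis by traces of water is a further drain. The fallback uses known chemistry and sets out from 4. The fluorine is exchanged for a hydroxyl group with the hydroxide surrogate 2-(methylsulfonyl)ethanol (NaH, DMF, 0 °C to 25 °C; SNAr by the alkoxide, then E1cB loss of methyl vinyl sulfone), which should give 3-acetyl-2-hydroxy-4,6-dimethoxybenzaldehyde F1. Wittig olefination of F1 with ethyl (triphenylphosphoranylidene)acetate in N,N-diethylaniline at reflux should give ethyl 3-(3-acetyl-2-hydroxy-4,6-dimethoxyphenyl)prop-2-enoate F2 as an E/Z mixture. At that temperature F2 isomerizes and lactonizes with loss of ethanol, and the route is rejoined at 7. The lactone then closes at the acyl carbon, but its oxygen still sits only where the fluorine was.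

Step 4. Insertion may be slow because the two methoxy groups make the coumarin a weak acceptor and the 5-methoxy group crowds C4, so that protodeboronation of 8 outruns addition; the same crowding may erode facial selectivity. The fallback sets out from 7 and builds the C4–phenyl bond first. An oxidative Heck reaction with 8 (Pd(OAc)2, 1,10-phenanthroline, O2, DMF, 80 °C) should give 8-acetyl-5,7-dimethoxy-4-phenyl-2H-chromen-2-one F3. NaOH in methanol opens F3 to disodium (2Z)-3-(3-acetyl-4,6-dimethoxy-2-oxidophenyl)-3-phenylprop-2-enoate F4. Asymmetric hydrogenation of F4 ([Rh(cod)2]BF4 with a chiral bisphosphine such as Chiraphos in the enantiomeric form that leads to the (R) acid, H2), then acidification with HCl, should give (3R)-3-(3-acetyl-2-hydroxy-4,6-dimethoxyphenyl)-3-phenylpropanoic acid F5. Acid-catalyzed lactonization (TsOH, toluene, 80 °C) can use only the C8a phenol, because the C5 oxygen is methylated, and returns to 9.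

Step 6. Once the C5 phenol is unmasked, the Lewis acid may open the lactone or move its acyl group from the C8a oxygen to the C5 oxygen. Acid may also close the 2′-hydroxychalcone to a flavanone, and the less activated methyl ethers may be cleaved incompletely. The fallback sets out from 7 and exchanges the methyl ethers for benzyl ethers at the coumarin stage, where the unsaturated lactone cannot migrate. BBr3 in CH2Cl2 should give 8-acetyl-5,7-dihydroxy-2H-chromen-2-one F6. Benzyl bromide and K2CO3 in DMF should give 8-acetyl-5,7-bis(benzyloxy)-2H-chromen-2-one F7. The conditions of step 4 should give (4R)-8-acetyl-5,7-bis(benzyloxy)-4-phenyl-3,4-dihydro-2H-chromen-2-one F8. The conditions of step 5 with 4-(benzyloxy)benzaldehyde should give (4R)-5,7-bis(benzyloxy)-8-[(2E)-3-[4-(benzyloxy)phenyl]prop-2-enoyl]-4-phenyl-3,4-dihydro-2H-chromen-2-one F9. BCl3 with pentamethylbenzene as benzyl cation scavenger in CH2Cl2 at −78 °C then removes the three benzyl groups, and the route is rejoined at 14.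

Further compounds
F1 | step 3 | 3-acetyl-2-hydroxy-4,6-dimethoxybenzaldehyde | CC(=O)c1c(O)c(C=O)c(OC)cc1OC
F2 | step 3 | ethyl 3-(3-acetyl-2-hydroxy-4,6-dimethoxyphenyl)prop-2-enoate (E/Z mixture) | CCOC(=O)C=Cc1c(O)c(C(C)=O)c(OC)cc1OC
F3 | step 4 | 8-acetyl-5,7-dimethoxy-4-phenyl-2H-chromen-2-one | O=C1C=C(c2ccccc2)c2c(OC)cc(OC)c(C(C)=O)c2O1
F4 | step 4 | disodium (2Z)-3-(3-acetyl-4,6-dimethoxy-2-oxidophenyl)-3-phenylprop-2-enoate | [Na+].[Na+].[O-]C(=O)/C=C(/c1ccccc1)c1c(OC)cc(OC)c(C(C)=O)c1[O-]
F5 | step 4 | (3R)-3-(3-acetyl-2-hydroxy-4,6-dimethoxyphenyl)-3-phenylpropanoic acid | OC(=O)C[C@H](c1ccccc1)c1c(OC)cc(OC)c(C(C)=O)c1O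
F6 | step 6 | 8-acetyl-5,7-dihydroxy-2H-chromen-2-one | O=C1C=Cc2c(O)cc(O)c(C(C)=O)c2O1
F7 | step 6 | 8-acetyl-5,7-bis(benzyloxy)-2H-chromen-2-one | O=C1C=Cc2c(OCc3ccccc3)cc(OCc3ccccc3)c(C(C)=O)c2O1
F8 | step 6 | (4R)-8-acetyl-5,7-bis(benzyloxy)-4-phenyl-3,4-dihydro-2H-chromen-2-one | O=C1C[C@H](c2ccccc2)c2c(OCc3ccccc3)cc(OCc3ccccc3)c(C(C)=O)c2O1
F9 | step 6 | (4R)-5,7-bis(benzyloxy)-8-[(2E)-3-[4-(benzyloxy)phenyl]prop-2-enoyl]-4-phenyl-3,4-dihydro-2H-chromen-2-one | O=C1C[C@H](c2ccccc2)c2c(OCc3ccccc3)cc(OCc3ccccc3)c(C(=O)/C=C/c3ccc(OCc4ccccc4)cc3)c2O1
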